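**Plan**

- Cuts: (a) the CH2–CH2 bond between the cyclohexenylmethyl carbon and the allylic CH2 of the chain; (b) in the cyclohexene ring, the C(CH3)=CH double bond and the CH2–CH2 bond ending at the CH2 beside the gem-dimethyl carbon, both in one annulation, which leaves a vinylphosphonium C2 unit and an acyclic keto acid; (c) the chromene C3=C4 alkene and the aryl O–C2 bond.
- Enabling feature: in the 2,6,6-trimethylcyclohex-2-enyl ring the CH=/CH2 pair is flanked by the methyl-bearing sp2 carbon (a former methyl ketone) and by the CH2 next to the quaternary carbon (a primary radical released from a CH2CO2H group). The pair can therefore be stitched in by radical addition to a vinylphosphonium salt followed by Wittig closure.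
- Forward order: keto acid, then the cyclohexene ring (key step), then the alpha-cyclogeranyl bromide; separately arene plus geranyl carbonate, then tertiary aryl ether, then the chromene ring by metathesis, then the E-allylic bromide; the halves are joined by a copper-catalysed Grignard coupling and desilylated.
- Stereochemistry: the ring CH comes from an Evans alkylation and is carried alpha to the ketone through the annulation; the chromene quaternary carbon comes from ligand-controlled asymmetric allylic O-alkylation; the E alkene comes from the geraniol skeleton and E-selective SeO2 oxidation.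

Key step: step 7

Assumption: in step 12 the ligand enantiomer used is the one that gives the (S)-ether.

Step 1
Reactants: 1 3,3-dimethylglutaric anhydride
Product: 2 5-methoxy-3,3-dimethyl-5-oxopentanoic acid
Conditions: MeOH, reflux
Reagents that add atoms: methanol, CO
Why: Alcoholysis of the symmetrical cyclic anhydride should give the half ester and so differentiate the two carboxyl termini, one of which later serves as the traceless radical precursor.

Step 2
Reactants: 2 5-methoxy-3,3-dimethyl-5-oxopentanoic acid; 3 (4S)-4-benzyl-1,3-oxazolidin-2-one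
Product: 4 methyl 5-[(4S)-4-benzyl-2-oxo-1,3-oxazolidin-3-yl]-3,3-dimethyl-5-oxopentanoate
Conditions: DCC, DMAP (0.1 equiv), CH2Cl2, 0 to 25 °C
Reagents that add atoms: none
Why: Carbodiimide-mediated N-acylation of the oxazolidinone by the free carboxyl group should leave the methyl ester untouched and installs the auxiliary for an Evans alkylation.

Step 3
Reactants: 4 methyl 5-[(4S)-4-benzyl-2-oxo-1,3-oxazolidin-3-yl]-3,3-dimethyl-5-oxopentanoate
Product: 6 methyl (4R)-4-[(benzyloxy)methyl]-5-[(4S)-4-benzyl-2-oxo-1,3-oxazolidin-3-yl]-3,3-dimethyl-5-oxopentanoate, via trichlorotitanium enolate 5 (not isolated)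
Conditions: TiCl4 (1.05 equiv), i-Pr2NEt (1.1 equiv), CH2Cl2, 0 °C; then BnOCH2Cl (2 equiv), 0 °C
Reagents that add atoms: benzyl chloromethyl ether, ClCOCc1ccccc1
Why: Soft enolisation should give the chelated Z-enolate, and the small oxocarbenium-like electrophile should attack the face anti to the benzyl group of the auxiliary (Evans alkylation), setting the new center as R although it adjoins the quaternary carbon.

Step 4
Reactants: 6 methyl (4R)-4-[(benzyloxy)methyl]-5-[(4S)-4-benzyl-2-oxo-1,3-oxazolidin-3-yl]-3,3-dimethyl-5-oxopentanoate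
Product: 7 methyl (4R)-4-[(benzyloxy)methyl]-5-(ethylsulfanyl)-3,3-dimethyl-5-oxopentanoate
Conditions: EtSH (3 equiv), n-BuLi (2.5 equiv), THF, −78 to 0 °C; aq. NH4Cl
Reagents that add atoms: ethanethiol (used as its lithium salt), CCS
Why: The small, soft thiolate should cleave the hindered imide at the exocyclic carbonyl (transthioesterification) without epimerising the alpha-center or attacking the methyl ester, and the auxiliary 3 is recovered.

Step 5
Reactants: 7 methyl (4R)-4-[(benzyloxy)methyl]-5-(ethylsulfanyl)-3,3-dimethyl-5-oxopentanoate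
Product: 8 methyl (4R)-4-[(benzyloxy)methyl]-3,3-dimethyl-5-oxohexanoate
Conditions: Me2CuLi (from MeLi and CuI, 2 equiv), Et2O, −78 °C; aq. NH4Cl
Reagents that add atoms: lithium dimethylcuprate, [Li+].C[Cu-]C
Why: Gilman cuprates convert thioesters into ketones without over-addition and ignore methyl esters, so the methyl ketone should form with the alpha-stereocenter intact (thioester–cuprate ketone synthesis).

Step 6
Reactants: 8 methyl (4R)-4-[(benzyloxy)methyl]-3,3-dimethyl-5-oxohexanoate
Product: 9 (4R)-4-[(benzyloxy)methyl]-3,3-dimethyl-5-oxohexanoic acid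
Conditions: Me3SnOH (5 equiv), 1,2-dichloroethane, 80 °C; then 1 M HCl work-up
Reagents that add atoms: trimethyltin hydroxide, C[Sn](C)(C)O
Why: This near-neutral ester hydrolysis should free the acid without the enolisation, epimerisation or loss of benzyloxide that aqueous hydroxide could cause at the beta-benzyloxy ketone.

Step 7
Reactants: 9 (4R)-4-[(benzyloxy)methyl]-3,3-dimethyl-5-oxohexanoic acid; 10 triphenyl(vinyl)phosphonium bromide
Product: 13 ({[(1S)-2,6,6-trimethylcyclohex-2-en-1-yl]methoxy}methyl)benzene, via oxoheptylphosphonium bromide 11 (not isolated), via phosphonium ylide 12 (not isolated)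
Conditions: 10 (1.2 equiv), Ir[dF(CF3)ppy]2(dtbbpy)PF6 (2 mol%), Cs2CO3 (0.2 equiv), degassed DMF (0.1 M), blue LEDs, 25 °C; then KOtBu (1.3 equiv), 0 to 40 °C
Reagents that add atoms: none
Why: Proposed new method: the carboxylate of 9 is oxidised by the photoexcited iridium catalyst and loses CO2 to give a primary radical at the CH2 next to the gem-dimethyl carbon, which adds to the unsubstituted terminus of the electron-poor vinylphosphonium salt 10; the alpha-phosphonio radical is reduced by the reduced catalyst and protonated by 9 to give salt 11, and KOtBu then forms ylide 12, which closes onto the methyl ketone. The closest known reaction types are the anionic conjugate addition–intramolecular Wittig annulation of keto-malonates with vinyltriphenylphosphonium bromide, the addition of alkyl radicals to vinylphosphonium salts, and the photoredox decarboxylative Giese reaction. The cyclohexene ring closes by 6-exo-trig attack of the ylide carbon on the ketone carbonyl followed by oxaphosphetane collapse, so the new double bond can only be endocyclic and cis. No new stereocenter is formed; the existing CH alpha to the ketone should be retained because one equivalent of base deprotonates the more acidic phosphonium C–H and because the adjacent quaternary carbon shields the tertiary alpha-hydrogen. The step needs intermolecular radical capture to outrun 1,5- and 1,6-hydrogen transfer, which the highly electrophilic cationic acceptor (also protected from oligomerisation by charge repulsion) should secure, and it needs ring closure to outrun beta-elimination of benzyloxide, which the slowly enolised hindered alpha-position favours.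

Step 8
Reactants: 13 ({[(1S)-2,6,6-trimethylcyclohex-2-en-1-yl]methoxy}methyl)benzene
Product: 14 [(1S)-2,6,6-trimethylcyclohex-2-en-1-yl]methanol
Conditions: Li, NH3(l)/THF, −78 °C; solid NH4Cl
Reagents that add atoms: none
Why: Dissolving-metal cleavage of the benzyl ether (Birch-type debenzylation) should leave the isolated trisubstituted alkene and the stereocenter untouched.

Step 9
Reactants: 14 [(1S)-2,6,6-trimethylcyclohex-2-en-1-yl]methanol
Product: 15 (6S)-6-(bromomethyl)-1,5,5-trimethylcyclohex-1-ene
Conditions: CBr4, PPh3, CH2Cl2, 0 to 25 °C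
Reagents that add atoms: carbon tetrabromide, BrC(Br)(Br)Br
Why: The Appel reaction should convert the primary alcohol into the bromide under neutral conditions at a carbon next to, but not at, the stereocenter, so no epimerisation is expected.

Step 10
Reactants: 16 2,5-dihydroxybenzaldehyde
Product: 17 2-hydroxy-5-{[tri(propan-2-yl)silyl]oxy}benzaldehyde
Conditions: i-Pr3SiCl (1.05 equiv), imidazole (2.2 equiv), DMF, 0 °C
Reagents that add atoms: chlorotri(propan-2-yl)silane, CC(C)[Si](Cl)(C(C)C)C(C)C
Why: The 2-hydroxyl is held in a hydrogen bond to the aldehyde, so silylation should occur selectively at the 5-hydroxyl.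

Step 11
Reactants: 18 geraniol, (2E)-3,7-dimethylocta-2,6-dien-1-ol
Product: 19 (2E)-3,7-dimethylocta-2,6-dien-1-yl methyl carbonate
Conditions: ClCO2Me, pyridine, CH2Cl2, 0 °C
Reagents that add atoms: methyl chloroformate, COC(=O)Cl
Why: Acylation of the primary allylic alcohol should give the carbonate leaving group needed for ionisation by zerovalent palladium.

Step 12
Reactants: 17 2-hydroxy-5-{[tri(propan-2-yl)silyl]oxy}benzaldehyde; 19 (2E)-3,7-dimethylocta-2,6-dien-1-yl methyl carbonate
Product: 20 2-{[(3S)-3,7-dimethylocta-1,6-dien-3-yl]oxy}-5-{[tri(propan-2-yl)silyl]oxy}benzaldehyde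
Conditions: Pd2(dba)3·CHCl3 (1 mol%), DACH-phenyl Trost ligand (3 mol%, enantiomer matched to the required configuration of 20), CH2Cl2, 25 °C
Reagents that add atoms: none
Why: Palladium-catalysed asymmetric allylic O-alkylation (Tsuji–Trost reaction) of the acidic phenol should take place at the more substituted terminus of the equilibrating pi-allyl complex, and the chiral pocket of the ligand should select the face that gives the tertiary ether center as S.

Step 13
Reactants: 20 2-{[(3S)-3,7-dimethylocta-1,6-dien-3-yl]oxy}-5-{[tri(propan-2-yl)silyl]oxy}benzaldehyde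
Product: 21 {4-{[(3S)-3,7-dimethylocta-1,6-dien-3-yl]oxy}-3-ethenylphenoxy}tri(propan-2-yl)silane
Conditions: MePPh3Br (1.5 equiv), KOtBu (1.4 equiv), THF, 0 °C; then 20, 0 to 25 °C
Reagents that add atoms: methyltriphenylphosphonium bromide, C[P+](c1ccccc1)(c1ccccc1)c1ccccc1.[Br-]
Why: Wittig methylenation of the aryl aldehyde should give the styrene partner for ring closure while the tertiary allyl aryl ether stays below its Claisen rearrangement temperature.

Step 14
Reactants: 21 {4-{[(3S)-3,7-dimethylocta-1,6-dien-3-yl]oxy}-3-ethenylphenoxy}tri(propan-2-yl)silane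
Product: 22 {[(2S)-2-methyl-2-(4-methylpent-3-en-1-yl)-2H-chromen-6-yl]oxy}tri(propan-2-yl)silane
Conditions: second-generation Grubbs catalyst RuCl2(=CHPh)(PCy3)(H2IMes) (3 mol%), CH2Cl2 (0.01 M), 25 °C
Reagents that add atoms: none
Why: Ring-closing metathesis of the two terminal vinyl groups should close the pyran ring faster than the catalyst engages the trisubstituted alkene, and no bond at the quaternary center is touched, so its configuration is kept.

Step 15
Reactants: 22 {[(2S)-2-methyl-2-(4-methylpent-3-en-1-yl)-2H-chromen-6-yl]oxy}tri(propan-2-yl)silane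
Product: 23 (2E)-2-methyl-5-[(2S)-2-methyl-6-{[tri(propan-2-yl)silyl]oxy}-2H-chromen-2-yl]pent-2-en-1-ol
Conditions: SeO2 (0.5 equiv), t-BuOOH (70% in water, 3 equiv), salicylic acid (0.1 equiv), CH2Cl2, 0 to 25 °C
Reagents that add atoms: selenium dioxide, O=[Se]=O; tert-butyl hydroperoxide (terminal oxidant), CC(C)(C)OO
Why: The ene reaction and [2,3]-sigmatropic shift of the allylseleninic acid (Riley oxidation) should hydroxylate the methyl group trans to the chain, which fixes the E geometry of the trisubstituted alkene of the target.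

Step 16
Reactants: 23 (2E)-2-methyl-5-[(2S)-2-methyl-6-{[tri(propan-2-yl)silyl]oxy}-2H-chromen-2-yl]pent-2-en-1-ol
Product: 24 {[(2S)-2-[(3E)-5-bromo-4-methylpent-3-en-1-yl]-2-methyl-2H-chromen-6-yl]oxy}tri(propan-2-yl)silane
Conditions: CBr4, PPh3, CH2Cl2, −20 °C
Reagents that add atoms: carbon tetrabromide, BrC(Br)(Br)Br
Why: Appel bromination of the primary allylic alcohol at low temperature should proceed by direct displacement and give the E-allylic bromide without allylic transposition.

Step 17
Reactants: 15 (6S)-6-(bromomethyl)-1,5,5-trimethylcyclohex-1-ene; 24 {[(2S)-2-[(3E)-5-bromo-4-methylpent-3-en-1-yl]-2-methyl-2H-chromen-6-yl]oxy}tri(propan-2-yl)silane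
Product: 26 {[(2S)-2-methyl-2-{(3E)-4-methyl-6-[(1S)-2,6,6-trimethylcyclohex-2-en-1-yl]hex-3-en-1-yl}-2H-chromen-6-yl]oxy}tri(propan-2-yl)silane, via alkylmagnesium bromide 25 (not isolated)
Conditions: 15, Mg (iodine-activated), THF, 40 °C; then Li2CuCl4 (5 mol%) and 24, THF, −40 to 0 °C
Reagents that add atoms: none
Why: Li2CuCl4-catalysed coupling of a primary alkyl Grignard reagent with a primary allylic bromide should occur at the bromide-bearing carbon with retention of the E geometry, joining the fragments without touching either stereocenter.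

Step 18
Reactants: 26 {[(2S)-2-methyl-2-{(3E)-4-methyl-6-[(1S)-2,6,6-trimethylcyclohex-2-en-1-yl]hex-3-en-1-yl}-2H-chromen-6-yl]oxy}tri(propan-2-yl)silane
Product: 27 (2S)-2-methyl-2-{(3E)-4-methyl-6-[(1S)-2,6,6-trimethylcyclohex-2-en-1-yl]hex-3-en-1-yl}-2H-chromen-6-ol
Conditions: Bu4NF (1.1 equiv), AcOH (1.1 equiv), THF, 0 °C
Reagents that add atoms: none
Why: Fluoride should cleave the aryl silyl ether selectively, and the acetic acid buffer keeps the oxidation-prone chromenol from standing as its phenoxide.

**Compound list**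

1 | 3,3-dimethylglutaric anhydride | CC1(C)CC(=O)OC(=O)C1 | starting material
2 | 5-methoxy-3,3-dimethyl-5-oxopentanoic acid | COC(=O)CC(C)(C)CC(=O)O | intermediate
3 | (4S)-4-benzyl-1,3-oxazolidin-2-one | O=C1N[C@@H](Cc2ccccc2)CO1 | starting material
4 | methyl 5-[(4S)-4-benzyl-2-oxo-1,3-oxazolidin-3-yl]-3,3-dimethyl-5-oxopentanoate | COC(=O)CC(C)(C)CC(=O)N1[C@@H](Cc2ccccc2)COC1=O | intermediate
5 | trichlorotitanium (Z)-enolate of 4 | COC(=O)CC(C)(C)/C=C(\O[Ti](Cl)(Cl)Cl)N1[C@@H](Cc2ccccc2)COC1=O | intermediate
6 | methyl (4R)-4-[(benzyloxy)methyl]-5-[(4S)-4-benzyl-2-oxo-1,3-oxazolidin-3-yl]-3,3-dimethyl-5-oxopentanoate | COC(=O)CC(C)(C)[C@@H](C(=O)N1[C@@H](Cc2ccccc2)COC1=O)COCc1ccccc1 | intermediate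
7 | methyl (4R)-4-[(benzyloxy)methyl]-5-(ethylsulfanyl)-3,3-dimethyl-5-oxopentanoate | COC(=O)CC(C)(C)[C@@H](C(=O)SCC)COCc1ccccc1 | intermediate
8 | methyl (4R)-4-[(benzyloxy)methyl]-3,3-dimethyl-5-oxohexanoate | COC(=O)CC(C)(C)[C@@H](C(C)=O)COCc1ccccc1 | intermediate
9 | (4R)-4-[(benzyloxy)methyl]-3,3-dimethyl-5-oxohexanoic acid | OC(=O)CC(C)(C)[C@@H](C(C)=O)COCc1ccccc1 | intermediate
10 | triphenyl(vinyl)phosphonium bromide | C=C[P+](c1ccccc1)(c1ccccc1)c1ccccc1.[Br-] | starting material
11 | {(5R)-5-[(benzyloxy)methyl]-4,4-dimethyl-6-oxoheptyl}triphenylphosphonium bromide | [Br-].c1ccccc1[P+](c1ccccc1)(c1ccccc1)CCCC(C)(C)[C@@H](C(C)=O)COCc1ccccc1 | intermediate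
12 | ylide of 11, (5R)-5-[(benzyloxy)methyl]-4,4-dimethyl-6-oxo-1-(triphenylphosphonio)heptan-1-ide | c1ccccc1[P+](c1ccccc1)(c1ccccc1)[CH-]CCC(C)(C)[C@@H](C(C)=O)COCc1ccccc1 | intermediate
13 | ({[(1S)-2,6,6-trimethylcyclohex-2-en-1-yl]methoxy}methyl)benzene | CC1=CCCC(C)(C)[C@@H]1COCc1ccccc1 | intermediate
14 | [(1S)-2,6,6-trimethylcyclohex-2-en-1-yl]methanol | CC1=CCCC(C)(C)[C@@H]1CO | intermediate
15 | (6S)-6-(bromomethyl)-1,5,5-trimethylcyclohex-1-ene | CC1=CCCC(C)(C)[C@@H]1CBr | intermediate
16 | 2,5-dihydroxybenzaldehyde | O=Cc1cc(O)ccc1O | starting material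
17 | 2-hydroxy-5-{[tri(propan-2-yl)silyl]oxy}benzaldehyde | O=Cc1cc(O[Si](C(C)C)(C(C)C)C(C)C)ccc1O | intermediate
18 | geraniol, (2E)-3,7-dimethylocta-2,6-dien-1-ol | CC(C)=CCC/C(C)=C/CO | starting material
19 | (2E)-3,7-dimethylocta-2,6-dien-1-yl methyl carbonate | CC(C)=CCC/C(C)=C/COC(=O)OC | intermediate
20 | 2-{[(3S)-3,7-dimethylocta-1,6-dien-3-yl]oxy}-5-{[tri(propan-2-yl)silyl]oxy}benzaldehyde | CC(C)=CCC[C@@](C)(C=C)Oc1ccc(O[Si](C(C)C)(C(C)C)C(C)C)cc1C=O | intermediate
21 | {4-{[(3S)-3,7-dimethylocta-1,6-dien-3-yl]oxy}-3-ethenylphenoxy}tri(propan-2-yl)silane | CC(C)=CCC[C@@](C)(C=C)Oc1ccc(O[Si](C(C)C)(C(C)C)C(C)C)cc1C=C | intermediate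
22 | {[(2S)-2-methyl-2-(4-methylpent-3-en-1-yl)-2H-chromen-6-yl]oxy}tri(propan-2-yl)silane | CC(C)=CCC[C@@]1(C)C=Cc2cc(O[Si](C(C)C)(C(C)C)C(C)C)ccc2O1 | intermediate
23 | (2E)-2-methyl-5-[(2S)-2-methyl-6-{[tri(propan-2-yl)silyl]oxy}-2H-chromen-2-yl]pent-2-en-1-ol | OC/C(C)=C/CC[C@@]1(C)C=Cc2cc(O[Si](C(C)C)(C(C)C)C(C)C)ccc2O1 | intermediate
24 | {[(2S)-2-[(3E)-5-bromo-4-methylpent-3-en-1-yl]-2-methyl-2H-chromen-6-yl]oxy}tri(propan-2-yl)silane | BrC/C(C)=C/CC[C@@]1(C)C=Cc2cc(O[Si](C(C)C)(C(C)C)C(C)C)ccc2O1 | intermediate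
25 | {[(1S)-2,6,6-trimethylcyclohex-2-en-1-yl]methyl}magnesium bromide | CC1=CCCC(C)(C)[C@@H]1C[Mg]Br | intermediate
26 | {[(2S)-2-methyl-2-{(3E)-4-methyl-6-[(1S)-2,6,6-trimethylcyclohex-2-en-1-yl]hex-3-en-1-yl}-2H-chromen-6-yl]oxy}tri(propan-2-yl)silane | CC1=CCCC(C)(C)[C@@H]1CC/C(C)=C/CC[C@@]1(C)C=Cc2cc(O[Si](C(C)C)(C(C)C)C(C)C)ccc2O1 | intermediate
27 | (2S)-2-methyl-2-{(3E)-4-methyl-6-[(1S)-2,6,6-trimethylcyclohex-2-en-1-yl]hex-3-en-1-yl}-2H-chromen-6-ol | CC1=CCCC(C)(C)[C@@H]1CC/C(C)=C/CC[C@@]1(C)C=Cc2cc(O)ccc2O1 | target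

**Step count and risks**

Total: 18 steps. Longest linear sequence: 11 steps (steps 1 to 9, then 17 and 18).

Most likely to fail:

1. Step 7 (Proposed new method). The primary radical may be lost to intramolecular hydrogen transfer or premature reduction before capture, or the ylide may be quenched or trigger beta-elimination before ring closure.
 Fallback (known chemistry; the two bonds are made in separate steps and the ring is closed by olefin metathesis), setting out from 9 and returning at 13. The acid 9 is esterified with N-hydroxyphthalimide (DIC, DMAP, CH2Cl2) to the redox-active ester F1. Photoredox decarboxylative radical allylation (Ru(bpy)3Cl2, Hantzsch ester, i-Pr2NEt, allyl phenyl sulfone, CH2Cl2, blue light) should then form the CH2–CH2 bond and give the octenone F2. Non-basic methylenation of the ketone with dimethyltitanocene Cp2TiMe2 (toluene, 70 °C) should give the diene F3. Ring-closing metathesis with the second-generation Grubbs catalyst (CH2Cl2, 40 °C) should form the C(CH3)=CH bond and deliver 13.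

2. Step 12. Attack at the less substituted allyl terminus or weak facial discrimination in the O-allylation of the ortho-formyl phenol would erode regio- and enantioselectivity.
 Fallback (stereocenter from a Sharpless epoxidation, chromene ring built by C–C then C–O coupling), setting out from 18 and returning at 22. Sharpless epoxidation of 18 (Ti(OiPr)4, L-(+)-diethyl tartrate, t-BuOOH, 4 Å sieves, CH2Cl2, −20 °C) should give the (2S,3S)-epoxy alcohol F4. Iodination (I2, PPh3, imidazole) gives the epoxy iodide F5, and reductive ring opening (zinc dust, EtOH, reflux) should give (S)-linalool F6 with the tertiary C–O bond untouched. Commercial 4-bromo-3-iodophenol is silylated (i-Pr3SiCl, imidazole) to the aryl silyl ether F7. Hydroboration of the vinyl group of F6 with 9-BBN followed by B-alkyl Suzuki coupling with F7 at the C–I bond (PdCl2(dppf), K3PO4, DMF/water, 50 °C) should give the bromoaryl carbinol F8. Palladium-catalysed intramolecular C–O coupling (Pd(OAc)2, 2-(di-tert-butylphosphino)-1,1'-binaphthyl, Cs2CO3, toluene, 80 °C) should close the chroman F9. Dehydrogenation with DDQ (benzene, 80 °C) should then give 22.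

3. Step 17. Formation of the hindered homoallylic Grignard reagent may be sluggish or accompanied by homocoupling and rearrangement, and attack at the remote allyl terminus may compete.
 Fallback (sulfone-stabilised carbanion in place of the organomagnesium), setting out from 14 and returning at 26. The alcohol 14 is converted with PhSSPh and n-Bu3P into the sulfide F10 and oxidised chemoselectively at sulfur ((NH4)6Mo7O24, H2O2, EtOH) to the sulfone F11. Deprotonation (n-BuLi, THF, −78 °C) and alkylation with 24 should give the alkylated sulfone F12 as a mixture of epimers at the sulfonyl-bearing carbon. Reductive desulfonylation (Na/Hg, Na2HPO4, MeOH/THF, −20 °C) should give 26.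

Further compounds
F1 | step 7 | 1,3-dioxoisoindolin-2-yl (4R)-4-[(benzyloxy)methyl]-3,3-dimethyl-5-oxohexanoate | O=C(CC(C)(C)[C@@H](C(C)=O)COCc1ccccc1)ON1C(=O)c2ccccc2C1=O
F2 | step 7 | (3R)-3-[(benzyloxy)methyl]-4,4-dimethyloct-7-en-2-one | C=CCCC(C)(C)[C@@H](C(C)=O)COCc1ccccc1
F3 | step 7 | (3R)-3-[(benzyloxy)methyl]-2,4,4-trimethylocta-1,7-diene | C=CCCC(C)(C)[C@@H](C(C)=C)COCc1ccccc1
F4 | step 12 | [(2S,3S)-3-methyl-3-(4-methylpent-3-en-1-yl)oxiran-2-yl]methanol | OC[C@@H]1O[C@@]1(C)CCC=C(C)C
F5 | step 12 | (2R,3S)-2-(iodomethyl)-3-methyl-3-(4-methylpent-3-en-1-yl)oxirane | IC[C@@H]1O[C@@]1(C)CCC=C(C)C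
F6 | step 12 | (3S)-3,7-dimethylocta-1,6-dien-3-ol, (S)-linalool | C=C[C@@](C)(O)CCC=C(C)C
F7 | step 12 | (4-bromo-3-iodophenoxy)tri(propan-2-yl)silane | CC(C)[Si](Oc1ccc(Br)c(I)c1)(C(C)C)C(C)C
F8 | step 12 | (3S)-1-(2-bromo-5-{[tri(propan-2-yl)silyl]oxy}phenyl)-3,7-dimethyloct-6-en-3-ol | CC(C)=CCC[C@](C)(O)CCc1cc(O[Si](C(C)C)(C(C)C)C(C)C)ccc1Br
F9 | step 12 | {[(2S)-2-methyl-2-(4-methylpent-3-en-1-yl)-3,4-dihydro-2H-chromen-6-yl]oxy}tri(propan-2-yl)silane | CC(C)=CCC[C@@]1(C)CCc2cc(O[Si](C(C)C)(C(C)C)C(C)C)ccc2O1
F10 | step 17 | phenyl{[(1S)-2,6,6-trimethylcyclohex-2-en-1-yl]methyl}sulfane | CC1=CCCC(C)(C)[C@@H]1CSc1ccccc1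
F11 | step 17 | ({[(1S)-2,6,6-trimethylcyclohex-2-en-1-yl]methyl}sulfonyl)benzene | CC1=CCCC(C)(C)[C@@H]1CS(=O)(=O)c1ccccc1
F12 | step 17 | {[(2S)-2-methyl-2-{(3E)-4-methyl-6-(phenylsulfonyl)-6-[(1S)-2,6,6-trimethylcyclohex-2-en-1-yl]hex-3-en-1-yl}-2H-chromen-6-yl]oxy}tri(propan-2-yl)silane, epimers at the sulfonyl carbon | CC1=CCCC(C)(C)[C@@H]1C(C/C(C)=C/CC[C@@]1(C)C=Cc2cc(O[Si](C(C)C)(C(C)C)C(C)C)ccc2O1)S(=O)(=O)c1ccccc1
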